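Its constants are those of an exercise; the run is a simulation.

The product forms from the intermediate, so I wanted to know how much intermediate still stood after the run as the partner charge went up.

    starting material + free catalyst → free catalyst + intermediate (k1 = 5.0 L mol⁻¹ h⁻¹)
    partner + second catalyst + intermediate → second catalyst + product (k2 = 11 L² mol⁻² h⁻¹)
    starting material + protic impurity → quenched substrate (k3 = 0.14 L mol⁻¹ h⁻¹)

all flasks: starting material 0.66 M; protic impurity 0.132 M; free catalyst 27 mM; second catalyst 6.6 mM; time 5.0 h
- Saturday's: partner 0.400 M
- Friday's: partner 0.500 M
- Tuesday's: partner 0.800 M

- "hardly changes" means that all values lie within two and a half points (for a concentration: within two and a half percent of the largest)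
- run time (Saturday's): 5.0 h

- amount of intermediate at the end, in percent of the starting material charged for Saturday's, Friday's, Tuesday's, in this order
- the shape of the row from first to last (rises all the way / rises, then falls / falls all the way / hardly changes / falls, then rises)

At the bench I would have said that Saturday's intermediate has a half-life by step two of 24 h, long against the 5.0 h run, so step two can be ignored. The intermediate then ends at whatever step one made, and the row hardly changes.

I reckoned that amount first. Against the free catalyst, starting material is lost at f = 0.135 h⁻¹, and against the protic impurity held at its charge at g = 0.0185 h⁻¹. Splitting the first-order loss over the run in the ratio f to g gave the share M made into intermediate: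

M = 47.1%

The partner enters neither step one nor step three, so I took M as one figure for Saturday's, Friday's and Tuesday's.

The flasks differ in the partner's concentration, and the partner enters step two, the drain on the intermediate. With the partner and the second catalyst held at their charges, step two is pseudo-first-order in intermediate, with κ the rate constant of step two times both concentrations. If the feed is steady, the intermediate grows in line with time, so its average is half its end value. Product over intermediate at the end, after the run time t, is then d = κt/2, which I called the drain share, and the intermediate is M/(1 + d):

Saturday's: κ = 0.0290 h⁻¹, d = 7.26%, intermediate 43.9%
Friday's: κ = 0.0363 h⁻¹, d = 9.08%, intermediate 43.2%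
Tuesday's: κ = 0.0581 h⁻¹, d = 14.5%, intermediate 41.2%

Here the bench rule stopped working. Tuesday's partner is twice Saturday's, and that opened a drop of 2.7 percentage points along my row, against a margin of 2.5 points, so I expected a fall.

The forecast gave 43.8%, 43% and 40.5%, with Tuesday's below my figure, and its shape was falls all the way: “The spread of 3.3 points exceeds 2.5, so the row falls all the way.”

The simulation gave 43.8%, 42.9% and 40.5%, and the shape falls all the way.

Saturday's ended with a reading of product over intermediate of 8.15%, a little above its d of 7.26%. Tuesday's read 16.8% against 14.5%. Tuesday's drain also worked through time: run for ten times as long, Tuesday's intermediate went from 40.5% to 20.8%.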